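**Retrosynthetic overview**
1. Labels: ring A = C1–C5 + C10, ring B = C5–C10; C18 = ester carbon and C19 = methyl on C4; C17 and C20 = methyls on C8 and C9; side chain C11–C16. β = the face carrying C11, α = the face carrying C20, C17 and H-5.
2. Feature: the quaternary C4 of ring A carries the exocyclic ester carbon C18 and a methyl. It is disconnected by a Favorskii ring contraction: C18 is taken back into the ring as the carbonyl of a ring-B-fused α-chloro cyclohept-4-enone (C18 between C3 and C4). Closing C3–C4 and cleaving C18–C3 deletes one ring atom.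
3. The chloride sits on C3, not on C4. The cyclopropanone is the same, but no C–Cl stereocentre has to be set: C4 is fixed by the enolate face on which the new bond forms (syn to H-5). Electrophilic chlorination at C4 would be expected to enter on that same face, and invertive closure would then give the C4 epimer.
4. The seven-membered ring comes from a 1-vinylcyclohexene by rhodium-vinylcarbenoid cyclopropanation/Cope rearrangement (formal 4+3). Ring B comes from 2-methylcyclohexenone by asymmetric conjugate methylation and Mukaiyama–Michael addition to methyl vinyl ketone.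
5. Order of ring formation: ring B (starting material), seven-membered ring (step 8), ring A by contraction (step 11), oxirane last (ketone → (E)-allylic alcohol → Sharpless epoxidation).

Key step: step 11

Assumption: the sense of induction of the copper–phosphoramidite catalyst (step 1) is taken to be the one that gives the configurations drawn; if a first run shows the opposite sense, the antipodal ligand is used and nothing else changes. The enantiomer of Rh2(PTAD)4 (step 8) is chosen from the result of a first run.

**Route**

Step 1
Reactants: 1 2-methylcyclohex-2-en-1-one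
Product: 3 trimethyl{[(3R)-2,3-dimethylcyclohex-1-en-1-yl]oxy}silane, via dimethylaluminium enolate 2 (not isolated)
Conditions: Me3Al, Cu(O2CC4H3S) (copper thiophene-2-carboxylate, 2 mol %), BINOL-derived phosphoramidite ligand with a bis(1-phenylethyl)amine unit (4 mol %), Et2O, −30 °C; then TMSOTf, THF, −30 to 0 °C
Reagents that add atoms: trimethylaluminium C[Al](C)C; trimethylsilyl triflate C[Si](C)(C)OS(=O)(=O)C(F)(F)F
Why: Copper-catalysed asymmetric conjugate addition places the C17 methyl on C8 under ligand control, and O-silylation of the aluminium enolate fixes the tetrasubstituted enol ether needed for the next C–C bond.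

Step 2
Reactants: 3 trimethyl{[(3R)-2,3-dimethylcyclohex-1-en-1-yl]oxy}silane; 4 methyl vinyl ketone
Product: 5 (2S,3R)-2,3-dimethyl-2-(3-oxobutyl)cyclohexan-1-one
Conditions: BF3·OEt2, iPrOH, CH2Cl2, −78 °C
Reagents that add atoms: none
Why: Mukaiyama–Michael addition in which the enone approaches C9 anti to the pseudoaxial C8 methyl of the enol ether half-chair, so the quaternary centre forms with the chain trans to C17.

Step 3
Reactants: 5 (2S,3R)-2,3-dimethyl-2-(3-oxobutyl)cyclohexan-1-one
Product: 6 (2S,3R)-2,3-dimethyl-2-[2-(2-methyl-1,3-dioxolan-2-yl)ethyl]cyclohexan-1-one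
Conditions: TMSOCH2CH2OTMS, TMSOTf (cat.), CH2Cl2, −78 °C
Reagents that add atoms: 1,2-bis(trimethylsilyloxy)ethane C[Si](C)(C)OCCO[Si](C)(C)C
Why: Noyori ketalisation at low temperature should select the unhindered methyl ketone over the ring ketone flanked by the quaternary C9.

Step 4
Reactants: 6 (2S,3R)-2,3-dimethyl-2-[2-(2-methyl-1,3-dioxolan-2-yl)ethyl]cyclohexan-1-one
Product: 7 (5R,6S)-5,6-dimethyl-6-[2-(2-methyl-1,3-dioxolan-2-yl)ethyl]cyclohex-1-en-1-yl trifluoromethanesulfonate
Conditions: KHMDS, THF, −78 °C; then PhNTf2, −78 to 0 °C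
Reagents that add atoms: N-phenylbis(trifluoromethanesulfonimide) O=S(=O)(N(c1ccccc1)S(=O)(=O)C(F)(F)F)C(F)(F)F
Why: The ketone can enolise only toward C5 because C9 is quaternary, so enolate O-triflation gives the C10=C5 enol triflate as a single regioisomer.

Step 5
Reactants: 7 (5R,6S)-5,6-dimethyl-6-[2-(2-methyl-1,3-dioxolan-2-yl)ethyl]cyclohex-1-en-1-yl trifluoromethanesulfonate
Product: 8 2-{2-[(1S,6R)-1,6-dimethyl-2-vinylcyclohex-2-en-1-yl]ethyl}-2-methyl-1,3-dioxolane (diene C2=C1–C10=C5)
Conditions: tributyl(vinyl)stannane, Pd(PPh3)4 (5 mol %), LiCl, THF, 65 °C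
Reagents that add atoms: tributyl(vinyl)stannane C=C[Sn](CCCC)(CCCC)CCCC
Why: Stille cross-coupling of the enol triflate, assisted by LiCl, installs C1 and C2 as a vinyl group and gives the 1-vinylcyclohexene.

Step 6
Reactants: 9 methyl 3-oxopentanoate
Product: 10 methyl 2-diazo-3-oxopentanoate
Conditions: 4-acetamidobenzenesulfonyl azide, Et3N, MeCN, 0 °C to rt
Reagents that add atoms: 4-acetamidobenzenesulfonyl azide CC(=O)Nc1ccc(cc1)S(=O)(=O)N=[N+]=[N-]
Why: Regitz diazo transfer to the active methylene of the β-keto ester.

Step 7
Reactants: 10 methyl 2-diazo-3-oxopentanoate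
Product: 11 methyl (Z)-3-[(tert-butyldimethylsilyl)oxy]-2-diazopent-3-enoate
Conditions: TBSOTf, Et3N, CH2Cl2, 0 °C
Reagents that add atoms: tert-butyldimethylsilyl triflate CC(C)(C)[Si](C)(C)OS(=O)(=O)C(F)(F)F
Why: Soft enolisation and O-silylation of the ketone gives the (Z)-silyloxyvinyl diazoacetate, a vinylcarbenoid precursor that carries the future C19 methyl on its vinyl terminus.

Step 8
Reactants: 8 2-{2-[(1S,6R)-1,6-dimethyl-2-vinylcyclohex-2-en-1-yl]ethyl}-2-methyl-1,3-dioxolane; 11 methyl (Z)-3-[(tert-butyldimethylsilyl)oxy]-2-diazopent-3-enoate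
Product: 13 ring-B-fused cyclohepta-1,4-diene with C3(CO2Me)=C18(OTBS) and C1=C10 (C4 methyl β; H-5 α), via cis-divinylcyclopropane 12 (not isolated)
Conditions: Rh2(PTAD)4 (1 mol %; the enantiomer that delivers cyclopropane 12 as drawn), hexane, −40 °C to rt, slow addition of 11
Reagents that add atoms: none
Why: The rhodium vinylcarbenoid cyclopropanates the less hindered terminal alkene C1=C2 to a cis-divinylcyclopropane, which undergoes Cope rearrangement through a boat transition state (formal 4+3 cycloaddition); the catalyst fixes the cyclopropane configuration, and this is relayed stereospecifically to C5 (new C4–C5 bond on the β face, anti to the axial C9 methyl), with C1=C10 formed in place.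

Step 9
Reactants: 13 ring-B-fused cyclohepta-1,4-diene silyl enol ether ester
Product: 15 ring-B-fused 2-methylcyclohept-4-enone (C18 ketone; C3 is CH2; C4 carries H and CH3; H-5 α), via β-keto ester 14 (not isolated)
Conditions: TBAF, AcOH, THF, 0 °C; solvent exchange; then LiCl, H2O, DMSO, 140 °C
Reagents that add atoms: none
Why: Fluoride cleaves the silyl enol ether to the β-keto ester, and Krapcho dealkoxycarbonylation removes the C3 ester under neutral conditions that spare the ketal, the alkene and the non-enolisable C5 centre.

Step 10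
Reactants: 15 ring-B-fused 2-methylcyclohept-4-enone
Product: 17 ring-B-fused 7-chloro-2-methylcyclohept-4-enone (chloride on C3; C3 epimers), via trimethylsilyl enol ether 16 (not isolated)
Conditions: LDA, TMSCl, THF, −78 °C; then NCS, THF, 0 °C
Reagents that add atoms: N-chlorosuccinimide ClN1C(=O)CCC1=O
Why: Kinetic deprotonation takes the C3 methylene and not the C4 methine, and the C3=C18 silyl enol ether is chlorinated by NCS only at C3 (regiospecific α-chlorination of a silyl enol ether); the C3 configuration does not matter.

Step 11
Reactants: 17 ring-B-fused 7-chloro-2-methylcyclohept-4-enone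
Product: 19 methyl (4S,5R,8R,9S)-ester of ring A/B with the ketal side chain (CO2Me β and CH3 α on C4; C1=C10), via cyclopropanone 18 (not isolated)
Conditions: NaOMe (3 equiv), Et2O with 2 vol % MeOH, 0 °C to reflux
Reagents that add atoms: sodium methoxide C[O-].[Na+]
Why: Methoxide reversibly removes the acidic C3–H (which epimerises the chloride) and also forms the C4 enolate; C4 displaces chloride at C3 in an intramolecular SN2 reaction to give cyclopropanone 18 (new C3–C4 bond), methoxide adds to C18, and the hemiketal anion cleaves C18–C3 toward the secondary rather than the tertiary carbanion, so C3 becomes the ring CH2 and C18 the ester on C4. This is the Favorskii rearrangement of a 2-chlorocycloalkanone with ring contraction, in the known variant where the halide is on the less substituted α-carbon and a tertiary α′-hydrogen is enolised (as in 21-halo-20-keto steroids). Ring A (C1–C5, C10) is closed by a 3-exo-tet C-alkylation inside the seven-membered ring followed by excision of C18; the C1=C10 alkene is not touched. The only new stereocentre, C4, is controlled by C5: C3 should bond to the enolate face syn to H-5 (the equatorial direction of the forming half-chair, with C6 staying equatorial), which places C18 axial and β and the methyl α; because the C3 epimers interconvert, the chloride configuration does not limit this. The step needs enolisation at C4 in the presence of the more acidic C3–H, the stated direction of cyclopropanone opening, and suppression of HCl loss toward C2 and of methoxide substitution. A heterogeneous methoxide medium with a proton shuttle and the carbanion-stability difference are relied on for these.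

Step 12
Reactants: 19 methyl ester with ketal side chain
Product: 20 methyl ester with 3-oxobutyl side chain (C13 methyl ketone)
Conditions: PPTS, acetone–H2O, 50 °C
Reagents that add atoms: water O
Why: Mild acid-catalysed ketal hydrolysis frees the C13 ketone without moving the C1=C10 alkene or touching the hindered ester.

Step 13
Reactants: 20 methyl ester with 3-oxobutyl side chain
Product: 21 diester with (E)-C13=C14 ethyl enoate side chain
Conditions: triethyl phosphonoacetate, NaH, THF, 0 to 50 °C; chromatographic removal of the minor Z isomer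
Reagents that add atoms: triethyl phosphonoacetate CCOC(=O)CP(=O)(OCC)OCC
Why: Horner–Wadsworth–Emmons olefination of the methyl ketone should give the trisubstituted (E)-enoate as the major isomer, and the C4 ester, which has no α-hydrogen and is neopentyl-like, is inert.

Step 14
Reactants: 21 diester with (E)-enoate side chain
Product: 22 (E)-allylic alcohol (C15 OH) with the C4 methyl ester intact
Conditions: DIBAL-H (2.2 equiv), CH2Cl2, −78 °C; Rochelle salt work-up
Reagents that add atoms: none
Why: DIBAL-H reduction of the unhindered conjugated ethyl ester to the allylic alcohol should be much faster than attack on the axial, fully substituted C4 methyl ester.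

Step 15
Reactants: 22 (E)-allylic alcohol
Product: 23 target, methyl (4S,5R,8R,9S,13R,14R)-13,14-epoxy-15-hydroxy ester (CNP0324371.2)
Conditions: Ti(OiPr)4, D-(−)-diethyl tartrate, tBuOOH, 4 Å molecular sieves, CH2Cl2, −20 °C
Reagents that add atoms: tert-butyl hydroperoxide CC(C)(C)OO
Why: Sharpless asymmetric epoxidation with D-(−)-diethyl tartrate delivers oxygen to the face of the (E)-allylic alcohol that gives the (13R,14R) epoxy alcohol (the same sense as geraniol to (2R,3R)-epoxygeraniol), and the C1=C10 alkene, which is not allylic to a hydroxyl, is left alone.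

**Compound list**
1 | 2-methylcyclohex-2-en-1-one | CC1=CCCCC1=O | starting material
2 | dimethylaluminium (3R)-2,3-dimethylcyclohex-1-en-1-olate | C[C@@H]1CCCC(O[Al](C)C)=C1C | intermediate
3 | trimethyl{[(3R)-2,3-dimethylcyclohex-1-en-1-yl]oxy}silane | C[C@@H]1CCCC(O[Si](C)(C)C)=C1C | intermediate
4 | methyl vinyl ketone | CC(=O)C=C | starting material
5 | (2S,3R)-2,3-dimethyl-2-(3-oxobutyl)cyclohexan-1-one | O=C1CCC[C@@H](C)[C@]1(C)CCC(C)=O | intermediate
6 | (2S,3R)-2,3-dimethyl-2-[2-(2-methyl-1,3-dioxolan-2-yl)ethyl]cyclohexan-1-one | O=C1CCC[C@@H](C)[C@]1(C)CCC2(C)OCCO2 | intermediate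
7 | (5R,6S)-5,6-dimethyl-6-[2-(2-methyl-1,3-dioxolan-2-yl)ethyl]cyclohex-1-en-1-yl trifluoromethanesulfonate | O=S(=O)(OC1=CCC[C@@H](C)[C@]1(C)CCC2(C)OCCO2)C(F)(F)F | intermediate
8 | 2-{2-[(1S,6R)-1,6-dimethyl-2-vinylcyclohex-2-en-1-yl]ethyl}-2-methyl-1,3-dioxolane | C=CC1=CCC[C@@H](C)[C@]1(C)CCC2(C)OCCO2 | intermediate
9 | methyl 3-oxopentanoate | CCC(=O)CC(=O)OC | starting material
10 | methyl 2-diazo-3-oxopentanoate | CCC(=O)C(=[N+]=[N-])C(=O)OC | intermediate
11 | methyl (Z)-3-[(tert-butyldimethylsilyl)oxy]-2-diazopent-3-enoate | COC(=O)C(=[N+]=[N-])/C(O[Si](C)(C)C(C)(C)C)=C/C | intermediate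
12 | cis-divinylcyclopropane: methyl cyclopropanecarboxylate carrying the (Z)-1-silyloxyprop-1-enyl group on C3 and the ring B cyclohexenyl group on C1, the two alkenyl groups cis | COC(=O)[C@@]1(/C(O[Si](C)(C)C(C)(C)C)=C/C)C[C@@H]1C2=CCC[C@@H](C)[C@]2(C)CCC3(C)OCCO3 | intermediate
13 | ring-B-fused cyclohepta-1,4-diene, C3(CO2Me)=C18(OTBS), C4 methyl β, H-5 α, C1=C10 | COC(=O)C1=C(O[Si](C)(C)C(C)(C)C)[C@H](C)[C@@H]2CC[C@@H](C)[C@](C)(CCC3(C)OCCO3)C2=CC1 | intermediate
14 | β-keto ester from 13 (C3 not defined; keto/enol mixture) | COC(=O)C1C(=O)[C@H](C)[C@@H]2CC[C@@H](C)[C@](C)(CCC3(C)OCCO3)C2=CC1 | intermediate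
15 | ring-B-fused 2-methylcyclohept-4-enone, (4R,5S,8R,9S) as formed; C4 is erased in step 11 | O=C1CCC=C2[C@@H](CC[C@@H](C)[C@]2(C)CCC3(C)OCCO3)[C@H]1C | intermediate
16 | C3=C18 trimethylsilyl enol ether of 15 | C[Si](C)(C)OC1=CCC=C2[C@@H](CC[C@@H](C)[C@]2(C)CCC3(C)OCCO3)[C@H]1C | intermediate
17 | ring-B-fused 7-chloro-2-methylcyclohept-4-enone (Cl on C3, both C3 epimers) | O=C1C(Cl)CC=C2[C@@H](CC[C@@H](C)[C@]2(C)CCC3(C)OCCO3)[C@H]1C | intermediate
18 | cyclopropanone with C3–C4 bond, C18 bridging on the β face | O=C1[C@H]2CC=C3[C@@H](CC[C@@H](C)[C@]3(C)CCC4(C)OCCO4)[C@@]12C | intermediate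
19 | methyl (4S,5R,8R,9S) ring A/B ester with ketal side chain | COC(=O)[C@@]1(C)CCC=C2[C@H]1CC[C@@H](C)[C@]2(C)CCC3(C)OCCO3 | intermediate
20 | methyl ester with 3-oxobutyl side chain | COC(=O)[C@@]1(C)CCC=C2[C@H]1CC[C@@H](C)[C@]2(C)CCC(C)=O | intermediate
21 | methyl ester with (E)-ethyl enoate side chain | COC(=O)[C@@]1(C)CCC=C2[C@H]1CC[C@@H](C)[C@]2(C)CC/C(C)=C/C(=O)OCC | intermediate
22 | methyl ester with (E)-allylic alcohol side chain | COC(=O)[C@@]1(C)CCC=C2[C@H]1CC[C@@H](C)[C@]2(C)CC/C(C)=C/CO | intermediate
23 | CNP0324371.2 | COC(=O)[C@@]1(C)CCC=C2[C@H]1CC[C@@H](C)[C@]2(C)CC[C@@]1(C)O[C@@H]1CO | target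

**Step count**
Total: 15 steps. Longest linear sequence: 13 steps (steps 1–5 and 8–15); steps 6–7 prepare the diazo partner.

**Steps most likely to fail**

Step 11. Enolisation at the hindered C4 may be outrun by loss of HCl toward the allylic C2 (conjugated dienone) or by methoxide attack at C18 and C3, and the facial preference at C4 may be incomplete. The fallback leaves ring contraction and builds ring A directly. It sets out from diene 8: Diels–Alder reaction with methyl acrylate (toluene, sealed tube, 120 °C) should add anti to the axial C9 methyl with the ester next to C5, giving the ring A ester with hydrogen on C4, F1. Deprotonation with LDA (THF, −78 °C) and methylation with MeI on the equatorial face of the ester enolate (syn to H-5) would then return to the route at 19.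

Step 8. The carbenoid may be intercepted by the ketal oxygens, the cyclopropanation of the hindered diene may be slow, or the catalyst and substrate preferences may be mismatched and erode the C5 selectivity. The fallback sets out from 8 and uses a gold vinylcarbenoid in place of the diazo compound. But-3-yn-2-yl pivalate F2 (from but-3-yn-2-ol, pivaloyl chloride, pyridine) with Ph3PAuCl/AgSbF6 (CH2Cl2, rt) undergoes 1,2-acyloxy shift; the carbenoid cyclopropanates the vinyl group to cis-divinylcyclopropane F3, which rearranges (Cope) to the C3=C18 enol pivalate F4, here under substrate control only. Methanolysis (K2CO3, MeOH) returns to the route at 15 and makes step 9 unnecessary.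

Step 13. Olefination of a methyl ketone may give poor E/Z selectivity, and any Z-enoate carried forward would end as the C13 epimer after epoxidation. The fallback sets out from 20 and builds the alkene by carbometalation. LDA and ClP(O)(OEt)2 (THF, −78 °C) give the terminal enol phosphate F5, more LDA eliminates it to the terminal alkyne F6, and Negishi carboalumination (Me3Al, Cp2ZrCl2, CH2Cl2) followed by paraformaldehyde should give the (E)-allylic alcohol only, returning to the route at 22.

**Further compounds**
F1 | step 11 | ring A methyl ester with hydrogen on C4 (Diels–Alder adduct, ester β; C4 is erased on enolisation) | COC(=O)[C@H]1CCC=C2[C@H]1CC[C@@H](C)[C@]2(C)CCC3(C)OCCO3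
F2 | step 8 | but-3-yn-2-yl pivalate (racemic) | CC(OC(=O)C(C)(C)C)C#C
F3 | step 8 | cis-divinylcyclopropane with 1-pivaloyloxyprop-1-enyl group on C3 (alkene geometry not defined) | [C@@H]1(C(OC(=O)C(C)(C)C)=CC)C[C@@H]1C2=CCC[C@@H](C)[C@]2(C)CCC3(C)OCCO3
F4 | step 8 | C3=C18 enol pivalate of 15 (C4 not defined) | CC(C)(C)C(=O)OC1=CCC=C2[C@@H](CC[C@@H](C)[C@]2(C)CCC3(C)OCCO3)C1C
F5 | step 13 | terminal enol diethyl phosphate of 20 | COC(=O)[C@@]1(C)CCC=C2[C@H]1CC[C@@H](C)[C@]2(C)CCC(=C)OP(=O)(OCC)OCC
F6 | step 13 | terminal alkyne from 20 | COC(=O)[C@@]1(C)CCC=C2[C@H]1CC[C@@H](C)[C@]2(C)CCC#C
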